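I must decide whether the 24.0 mM of L charged to this flask is enough to spend the Z, or whether I should charge more.

| setting | north-east | south | flask |
|---|---|---|---|
| Z | 16 mM | 16 mM | 16 mM |
| L | 24 mM | 36 mM | 24.0 mM |
| remark | the very flask that is asked about, followed so far | run made earlier |  |
| time |  |  | 10 h |

north-east run (percent of the Z charged)

| time / min | Z / % | J / % |
|---|---|---|
| 30.0 | 69 | 32 |
| 60.0 | 25 | 74 |
| 90.0 | 9 | 89 |
| 120 | 10 | 90 |

south run (percent of the Z charged)

| time / h | Z / % | J / % |
|---|---|---|
| 0.333 | 67 | 33 |
| 0.667 | 13 | 89 |
| 1.50 | 0 | 97 |
| 4.00 | 0 | 101 |

(each reading ± 2 percentage points)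

* the state of affairs at 10 h: stopped, and by what, or still going (it is still moving / all of Z has reacted / L has run out first)
* how much of the Z has reacted by 10 h
* how much J there is at 10 h, in percent of the Z charged

- the numbers in the tables scatter with a standard deviation of 2 percentage points
- the reaction counts as stopped when no species that holds the Z changes by six tenths of a point or more over the second half of the time

I turn the question round: for Z to end at zero in this flask, each Z may use at most the L per Z charged.

critical ratio = 24.0 mM / 16 mM = 1.50

The north-east run is this flask so far, and its last two readings hold Z near 9.50%, against a scatter of 2 percentage points. If L is what stopped it, I can read what each Z has used: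

L cost = 24 mM / (16 mM × 90.5%) = 1.66

This L cost, the L charged divided by the Z reacted at the stop, is higher than the critical ratio, but that follows from its definition while some Z remains, and I assumed that L stopped the north-east run, so this comparison cannot show what stopped it.

Going round once more, I put the cost into the south run, where Z needs 26.5 mM of L. That is less than the 36 mM charged, and Z there reads 0%, which fits L as the limiting reagent of the north-east run. I commit to 90.5% reacted.

The forecast gives L has run out first, with 90% reacted and 90% of J, a little below my figure, and says “it should stay on the plateau”.

The flask gives L has run out first, with 97.8% reacted and 97.8% of J.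

    Z + L + J → 2 J (k = 400 L² mol⁻² min⁻¹)
    Z + L → J (k = 0.0580 L mol⁻¹ min⁻¹)
    L → G (k = 0.00630 min⁻¹)

With 2.2% of Z left at 10.0 h, the L cost of this flask is 1.53, lower than my 1.66 and slightly above the critical 1.50. A neighbouring flask has 14 mM of L, with Z as before, and I reckon it with both costs:

14 mM / (1.66 × 16 mM) = 52.7%

14 mM / (1.53 × 16 mM) = 57.2%

That neighbouring flask gives 57.0% reacted at 10.0 h, with 43.0% of its Z left and L at 0% of its charge.

The earlier runs and the new flask were computed on assumed constants, noise included.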